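**Assumption:** CNP0150481.2 is taken exactly as the given SMILES, which is the (1R,6R,7R,8R,10S) isomer in germacrane numbering (4Z alkene, trans-fused 6,12-lactone, 1,10-oxirane, 14-acetate, 8-methacrylate). Germacrane numbers C1–C15 are used below as position shorthand.

## Retrosynthetic overview

1. Target ⇒ 8-hydroxy macrolide 21 by a final methacryloylation at C8.
2. 21 ⇒ acyclic (Z)-enal / 2-(bromomethyl)enoate 19: one ligand-controlled chromium-catalysed allylation closes the ten-membered carbocycle (C6–C7) and, by lactonisation in the same flask, the γ-lactone (new step).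
3. Oxirane (first ring) ⇐ Shi-ketone epoxidation of the acyclic C1=C10 alkene at the enal stage, where every other alkene is electron-poor.
4. C8 (first stereocentre) ⇐ L-proline-catalysed α-aminoxylation of achiral aldehyde 10, with the olefination that builds C7=C11 in the same pot.
5. Achiral chain ⇐ anti-carbomagnesiation/iodination of propargyl alcohol, then B-alkyl Suzuki coupling with the 9-BBN adduct of (Z)-3-methylpenta-2,4-dien-1-ol. Ring order: oxirane, then carbocycle and lactone together.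

## Route

Step 1
Reactants: 1 prop-2-yn-1-ol; 2 [2-(1,3-dioxolan-2-yl)ethyl]magnesium bromide
Product: 4 (2Z)-2-[2-(1,3-dioxolan-2-yl)ethyl]-3-iodoprop-2-en-1-ol, via alkenylmagnesium chelate 3 (not isolated)
Conditions: 2 (3 equiv), CuI (10 mol%), THF/Et2O, −10 °C to rt; then I2, −40 °C to 0 °C
Reagents that add atoms: iodine (II)
Why: copper-catalysed anti-carbomagnesiation of the propargylic alkoxide (Duboudin reaction) puts the alkyl group on C10 and magnesium on C1 cis to the CH2O arm in a five-membered chelate, and iodinolysis with retention fixes the trisubstituted alkene geometry (C14 cis to the future C2; no stereocentre).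

Step 2
Reactants: 4 (2Z)-2-[2-(1,3-dioxolan-2-yl)ethyl]-3-iodoprop-2-en-1-ol
Product: 5 [(2Z)-2-[2-(1,3-dioxolan-2-yl)ethyl]-3-iodoprop-2-en-1-yl] acetate
Conditions: Ac2O, pyridine, DMAP (5 mol%), CH2Cl2, 0 °C
Reagents that add atoms: acetic anhydride (CC(=O)OC(C)=O)
Why: DMAP-catalysed O-acylation of the only hydroxyl installs the C14 acetate of the target before any other alcohol is present.

Step 3
Reactants: 6 (2Z)-3-methylpent-2-en-4-yn-1-ol
Product: 7 (2Z)-3-methylpenta-2,4-dien-1-ol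
Conditions: H2 (1 atm), Pd on CaCO3 poisoned with Pb(OAc)2 (5 wt%), quinoline, EtOAc, rt
Reagents that add atoms: none
Why: Lindlar semi-hydrogenation of the terminal alkyne stops at the alkene and leaves the Z-trisubstituted alkene untouched.

Step 4
Reactants: 7 (2Z)-3-methylpenta-2,4-dien-1-ol; 5 [(2Z)-2-[2-(1,3-dioxolan-2-yl)ethyl]-3-iodoprop-2-en-1-yl] acetate
Product: 9 [(2Z,6Z)-2-[2-(1,3-dioxolan-2-yl)ethyl]-8-hydroxy-6-methylocta-2,6-dien-1-yl] acetate, via bis-9-BBN adduct 8 (not isolated)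
Conditions: 7, 9-BBN (2.2 equiv), THF, 0 °C to rt; then 5, PdCl2(dppf) (5 mol%), AsPh3 (10 mol%), K3PO4 (3 M aq.), DMF, rt
Reagents that add atoms: none
Why: 9-BBN adds anti-Markovnikov to the terminal vinyl group only (the alcohol rides as its borinate), and the B-alkyl Suzuki–Miyaura coupling forms C1–C2 with retention at the alkenyl iodide, which adds to zerovalent palladium far faster than the allylic acetate ionises.

Step 5
Reactants: 9 [(2Z,6Z)-2-[2-(1,3-dioxolan-2-yl)ethyl]-8-hydroxy-6-methylocta-2,6-dien-1-yl] acetate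
Product: 10 [(2Z,6Z)-8-hydroxy-6-methyl-2-(3-oxopropyl)octa-2,6-dien-1-yl] acetate
Conditions: PPTS (20 mol%), acetone/H2O (10:1), 50 °C
Reagents that add atoms: water (O)
Why: mild acid-catalysed acetal hydrolysis frees the C7 aldehyde without touching the allylic acetate or the alkenes.

Step 6
Reactants: 10 [(2Z,6Z)-8-hydroxy-6-methyl-2-(3-oxopropyl)octa-2,6-dien-1-yl] acetate; 11 trimethyl phosphonoacetate; 12 formaldehyde (used as paraformaldehyde)
Product: 15 methyl (2E,4R,6Z,10Z)-6-(acetoxymethyl)-4-(anilinooxy)-12-hydroxy-2-(hydroxymethyl)-10-methyldodeca-2,6,10-trienoate, via α-aminoxy aldehyde 13 (not isolated), via hydroxymethyl phosphonate 14 (not isolated)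
Conditions: (a) 10, PhNO (1.0 equiv), L-proline (20 mol%), MeCN, −20 °C; (b) second flask: 11, 12, piperidine (5 mol%), MeOH, 60 °C, evaporate; (c) residue of (b), LiCl, DBU, MeCN, added to (a), −20 °C to 0 °C
Reagents that add atoms: nitrosobenzene (O=Nc1ccccc1)
Why: the L-proline enamine takes nitrosobenzene oxygen on the face directed by the carboxylic acid (O-nitroso aldol, α-aminoxylation) to set C8 as R, and the labile aldehyde is trapped at once by a Masamune–Roush Horner–Wadsworth–Emmons olefination that gives the E-enoate (C8 trans to the ester).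

Step 7
Reactants: 15 methyl (2E,4R,6Z,10Z)-6-(acetoxymethyl)-4-(anilinooxy)-12-hydroxy-2-(hydroxymethyl)-10-methyldodeca-2,6,10-trienoate
Product: 16 methyl (2E,4R,6Z,10Z)-6-(acetoxymethyl)-4,12-dihydroxy-2-(hydroxymethyl)-10-methyldodeca-2,6,10-trienoate
Conditions: Zn dust, AcOH/THF (1:4), rt
Reagents that add atoms: none
Why: zinc in acetic acid reduces the weak N–O bond (reductive N–O cleavage) and spares the acetate and the E-enoate, whose geometry keeps the new C8 hydroxyl from lactonising.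

Step 8
Reactants: 16 methyl (2E,4R,6Z,10Z)-6-(acetoxymethyl)-4,12-dihydroxy-2-(hydroxymethyl)-10-methyldodeca-2,6,10-trienoate
Product: 17 methyl (2E,4R,6Z,10Z)-6-(acetoxymethyl)-4-hydroxy-2-(hydroxymethyl)-10-methyl-12-oxododeca-2,6,10-trienoate
Conditions: activated MnO2 (15 equiv), CH2Cl2, 0 °C to rt, monitored
Reagents that add atoms: none
Why: MnO2 oxidises the electron-rich primary allylic alcohol at C6 much faster than the two allylic alcohols on the electron-poor enoate, and the Z-enal geometry survives as in the nerol-to-neral oxidation.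

Step 9
Reactants: 17 methyl (2E,4R,6Z,10Z)-6-(acetoxymethyl)-4-hydroxy-2-(hydroxymethyl)-10-methyl-12-oxododeca-2,6,10-trienoate
Product: 18 methyl (2E,4R)-5-[(2S,3R)-2-(acetoxymethyl)-3-[(3Z)-3-methyl-5-oxopent-3-en-1-yl]oxiran-2-yl]-4-hydroxy-2-(hydroxymethyl)pent-2-enoate
Conditions: 1,2:4,5-di-O-isopropylidene-β-D-erythro-2,3-hexodiulo-2,6-pyranose (D-fructose-derived Shi ketone, 30 mol%), KHSO5 (as 2KHSO5·KHSO4·K2SO4, 1.5 equiv), K2CO3, Bu4NHSO4 (5 mol%), Na2B4O7/Na2(EDTA) buffer, MeCN/dimethoxymethane/H2O, pH 10.5, −10 °C to 0 °C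
Reagents that add atoms: potassium peroxymonosulfate ([K+].OOS(=O)(=O)[O-])
Why: the chiral dioxirane epoxidises the only electron-rich alkene (C1=C10; the enal and enoate alkenes are inert) through the spiro transition state with the vinylic hydrogen in the hindered quadrant, which for this alkene geometry delivers oxygen to the face that gives the (1R,10S) oxirane (Shi epoxidation).

Step 10
Reactants: 18 methyl (2E,4R)-5-[(2S,3R)-2-(acetoxymethyl)-3-[(3Z)-3-methyl-5-oxopent-3-en-1-yl]oxiran-2-yl]-4-hydroxy-2-(hydroxymethyl)pent-2-enoate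
Product: 19 methyl (2Z,4R)-5-[(2S,3R)-2-(acetoxymethyl)-3-[(3Z)-3-methyl-5-oxopent-3-en-1-yl]oxiran-2-yl]-2-(bromomethyl)-4-hydroxypent-2-enoate
Conditions: CBr4 (1.1 equiv), PPh3 (1.15 equiv), CH2Cl2, −30 °C to 0 °C
Reagents that add atoms: tetrabromomethane (BrC(Br)(Br)Br)
Why: the Appel reaction brominates the primary allylic alcohol in preference to the secondary one under neutral conditions that the oxirane and the Z-enal tolerate.

Step 11
Reactants: 19 methyl (2Z,4R)-5-[(2S,3R)-2-(acetoxymethyl)-3-[(3Z)-3-methyl-5-oxopent-3-en-1-yl]oxiran-2-yl]-2-(bromomethyl)-4-hydroxypent-2-enoate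
Product: 21 (1R,6R,7R,8R,10S)-14-acetoxy-1,10-epoxy-8-hydroxygermacra-4(Z),11(13)-dien-12,6-olide, via seco hydroxy ester 20 (not isolated)
Conditions: CrCl2 (15 mol%), (S,S)-3,6-di-tert-butyl-1,8-bis(4-isopropyl-4,5-dihydrooxazol-2-yl)-9H-carbazole (18 mol%), Mn powder (3 equiv), Cp2ZrCl2 (1.5 equiv), iPr2NEt (0.5 equiv), THF/MeCN, rt, 19 added by syringe pump over 12 h (final 0.002 M); aq. NH4Cl; then PPTS (10 mol%), CH2Cl2, rt
Reagents that add atoms: none
Why: Proposed new method: a ligand-controlled, chromium-catalysed macrocyclising 2-(methoxycarbonyl)allylation in which divalent chromium (turned over by Mn powder and Cp2ZrCl2) converts the allylic bromide into an allylchromium species held by the tridentate carbazole-bis(oxazoline), this equilibrates to the isomer with C8 trans to CH2Cr and adds through a closed six-membered chair to the Si face of the tethered Z-enal (attack anti to the C9 chain with H-8 eclipsing the alkene), giving the 6,7-anti adduct (6R,7R) that lactonises to the trans-fused methylene lactone, the closest known reactions being the stoichiometric CrCl2 ring closures of ω-formyl 2-(bromomethyl)enoates to germacranolides and the intermolecular carbazole-bis(oxazoline)/chromium-catalysed enantioselective 2-(alkoxycarbonyl)allylation of aldehydes (Nozaki–Hiyama–Kishi type).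

Step 12
Reactants: 21 (1R,6R,7R,8R,10S)-14-acetoxy-1,10-epoxy-8-hydroxygermacra-4(Z),11(13)-dien-12,6-olide
Product: 22 (1R,6R,7R,8R,10S)-14-acetoxy-1,10-epoxy-8-(methacryloyloxy)germacra-4(Z),11(13)-dien-12,6-olide (CNP0150481.2)
Conditions: methacrylic anhydride (1.5 equiv), Et3N, DMAP (10 mol%), CH2Cl2, 0 °C
Reagents that add atoms: methacrylic anhydride (C=C(C)C(=O)OC(=O)C(C)=C)
Why: DMAP-catalysed acyl transfer to the only free hydroxyl (C8) completes the target without disturbing the methylene lactone, the acetate or the oxirane.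

## Compound list

1 | prop-2-yn-1-ol | C#CCO | starting material
2 | [2-(1,3-dioxolan-2-yl)ethyl]magnesium bromide | Br[Mg]CCC1OCCO1 | starting material
3 | alkenylmagnesium chelate, 4-[2-(1,3-dioxolan-2-yl)ethyl]-2,5-dihydro-1,2-oxamagnesole | [Mg]1OCC(CCC2OCCO2)=C1 | intermediate
4 | (2Z)-2-[2-(1,3-dioxolan-2-yl)ethyl]-3-iodoprop-2-en-1-ol | I/C=C(\CO)CCC1OCCO1 | intermediate
5 | [(2Z)-2-[2-(1,3-dioxolan-2-yl)ethyl]-3-iodoprop-2-en-1-yl] acetate | I/C=C(\COC(C)=O)CCC1OCCO1 | intermediate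
6 | (2Z)-3-methylpent-2-en-4-yn-1-ol | OC/C=C(C)\C#C | starting material
7 | (2Z)-3-methylpenta-2,4-dien-1-ol | OC/C=C(C)\C=C | intermediate
8 | bis-9-BBN adduct, 9-[(3Z)-5-(9-borabicyclo[3.3.1]nonan-9-yloxy)-3-methylpent-3-en-1-yl]-9-borabicyclo[3.3.1]nonane | C(/C=C(C)\CCB1C2CCCC1CCC2)OB1C2CCCC1CCC2 | intermediate
9 | [(2Z,6Z)-2-[2-(1,3-dioxolan-2-yl)ethyl]-8-hydroxy-6-methylocta-2,6-dien-1-yl] acetate | OC/C=C(C)\CC/C=C(\COC(C)=O)CCC1OCCO1 | intermediate
10 | [(2Z,6Z)-8-hydroxy-6-methyl-2-(3-oxopropyl)octa-2,6-dien-1-yl] acetate | OC/C=C(C)\CC/C=C(\COC(C)=O)CCC=O | intermediate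
11 | trimethyl phosphonoacetate | COC(=O)CP(=O)(OC)OC | starting material
12 | formaldehyde (used as paraformaldehyde) | C=O | starting material
13 | α-aminoxy aldehyde, [(2Z,6Z)-2-[(2R)-2-(anilinooxy)-3-oxopropyl]-8-hydroxy-6-methylocta-2,6-dien-1-yl] acetate | OC/C=C(C)\CC/C=C(\COC(C)=O)C[C@@H](ONc1ccccc1)C=O | intermediate
14 | hydroxymethyl phosphonate, methyl 2-(dimethoxyphosphoryl)-3-hydroxypropanoate | COC(=O)C(CO)P(=O)(OC)OC | intermediate
15 | methyl (2E,4R,6Z,10Z)-6-(acetoxymethyl)-4-(anilinooxy)-12-hydroxy-2-(hydroxymethyl)-10-methyldodeca-2,6,10-trienoate | OC/C=C(C)\CC/C=C(\COC(C)=O)C[C@@H](ONc1ccccc1)/C=C(\CO)C(=O)OC | intermediate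
16 | methyl (2E,4R,6Z,10Z)-6-(acetoxymethyl)-4,12-dihydroxy-2-(hydroxymethyl)-10-methyldodeca-2,6,10-trienoate | OC/C=C(C)\CC/C=C(\COC(C)=O)C[C@@H](O)/C=C(\CO)C(=O)OC | intermediate
17 | methyl (2E,4R,6Z,10Z)-6-(acetoxymethyl)-4-hydroxy-2-(hydroxymethyl)-10-methyl-12-oxododeca-2,6,10-trienoate | O=C/C=C(C)\CC/C=C(\COC(C)=O)C[C@@H](O)/C=C(\CO)C(=O)OC | intermediate
18 | methyl (2E,4R)-5-[(2S,3R)-2-(acetoxymethyl)-3-[(3Z)-3-methyl-5-oxopent-3-en-1-yl]oxiran-2-yl]-4-hydroxy-2-(hydroxymethyl)pent-2-enoate | O=C/C=C(C)\CC[C@H]1O[C@]1(COC(C)=O)C[C@@H](O)/C=C(\CO)C(=O)OC | intermediate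
19 | methyl (2Z,4R)-5-[(2S,3R)-2-(acetoxymethyl)-3-[(3Z)-3-methyl-5-oxopent-3-en-1-yl]oxiran-2-yl]-2-(bromomethyl)-4-hydroxypent-2-enoate | O=C/C=C(C)\CC[C@H]1O[C@]1(COC(C)=O)C[C@@H](O)/C=C(\CBr)C(=O)OC | intermediate
20 | seco hydroxy ester, methyl (1R,6R,7R,8R,10S)-14-acetoxy-1,10-epoxy-6,8-dihydroxygermacra-4(Z),11(13)-dien-12-oate | O[C@@H]1C[C@@]2(COC(C)=O)O[C@@H]2CC/C(C)=C\[C@@H](O)[C@@H]1C(=C)C(=O)OC | intermediate
21 | (1R,6R,7R,8R,10S)-14-acetoxy-1,10-epoxy-8-hydroxygermacra-4(Z),11(13)-dien-12,6-olide | O[C@@H]1C[C@@]2(COC(C)=O)O[C@@H]2CC/C(C)=C\[C@H]2OC(=O)C(=C)[C@@H]21 | intermediate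
22 | (1R,6R,7R,8R,10S)-14-acetoxy-1,10-epoxy-8-(methacryloyloxy)germacra-4(Z),11(13)-dien-12,6-olide (CNP0150481.2) | C=C(C)C(=O)O[C@@H]1C[C@@]2(COC(C)=O)O[C@@H]2CC/C(C)=C\[C@H]2OC(=O)C(=C)[C@@H]21 | target

## Step count and risks

Total: 12 steps. Longest linear sequence: 11 steps (1, 2, 4, 5, 6, 7, 8, 9, 10, 11, 12 from prop-2-yn-1-ol); step 3 prepares the coupling partner.

Stereocentre bookkeeping: C8 in step 6 (L-proline), C1 and C10 in step 9 (Shi ketone), C6 and C7 in step 11. None is touched afterwards.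

The three steps most likely to fail:

**Step 11 (the proposed new ring closure).** The catalytic cycle may stall at the high dilution needed, and the ligand sense for this enal is extrapolated from simple aldehydes, so it may oppose the C8 bias; the antipodal ligand is the immediate control. The fallback uses known chemistry and replaces catalyst control by substrate control. From 19, TESCl/imidazole gives the silyl ether methyl (2Z,4R)-5-[(2S,3R)-2-(acetoxymethyl)-3-[(3Z)-3-methyl-5-oxopent-3-en-1-yl]oxiran-2-yl]-2-(bromomethyl)-4-(triethylsilyloxy)pent-2-enoate F1. Stoichiometric CrCl2 in DMF/THF at high dilution then closes the ring. This is the established chromium-mediated closure of ω-formyl 2-(bromomethyl)enoates to germacranolides, and the bulky non-chelating silyl ether keeps C8 trans to CH2Cr. It gives the 8-O-triethylsilyl ether of hydroxy lactone 21 F2, and AcOH/THF/H2O brings the route back at 21.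

**Step 9 (Shi epoxidation beside a free Z-enal).** Peroxymonosulfate at pH 10.5 can oxidise the aldehyde or isomerise the enal. The fallback postpones the oxirane until after ring closure. From 17, CBr4/PPh3 gives methyl (2Z,4R,6Z,10Z)-6-(acetoxymethyl)-2-(bromomethyl)-4-hydroxy-10-methyl-12-oxododeca-2,6,10-trienoate F3. CrCl2 in DMF (a donor solvent that tolerates the free hydroxyl) closes the ring to (6R,7R,8R)-14-acetoxy-8-hydroxygermacra-1(10)Z,4Z,11(13)-trien-12,6-olide F4. VO(acac)2/t-BuOOH, directed by the homoallylic 8-hydroxyl to the strained C1(10) alkene from the ring periphery, then returns to 21.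

**Step 8 (MnO2 selectivity among three allylic alcohols).** Over-oxidation at C13 or C8 is possible. The fallback is a protecting-group route. From 16, 2,2-dimethoxypropane/PPTS ties the cis-1,4-diol (8-OH and 13-OH) into methyl (7R)-7-[(2Z,6Z)-2-(acetoxymethyl)-8-hydroxy-6-methylocta-2,6-dien-1-yl]-2,2-dimethyl-4,7-dihydro-1,3-dioxepine-5-carboxylate F5; any mixed acetal at the C6 hydroxyl falls off on aqueous work-up. Dess–Martin periodinane oxidises the one free alcohol to methyl (7R)-7-[(2Z,6Z)-2-(acetoxymethyl)-6-methyl-8-oxoocta-2,6-dien-1-yl]-2,2-dimethyl-4,7-dihydro-1,3-dioxepine-5-carboxylate F6, and AcOH/THF/H2O returns to 17.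

## Further compounds

F1 | step 11 | methyl (2Z,4R)-5-[(2S,3R)-2-(acetoxymethyl)-3-[(3Z)-3-methyl-5-oxopent-3-en-1-yl]oxiran-2-yl]-2-(bromomethyl)-4-(triethylsilyloxy)pent-2-enoate | O=C/C=C(C)\CC[C@H]1O[C@]1(COC(C)=O)C[C@@H](O[Si](CC)(CC)CC)/C=C(\CBr)C(=O)OC
F2 | step 11 | 8-O-triethylsilyl ether of hydroxy lactone 21 (configuration as in 21) | CC[Si](CC)(CC)O[C@@H]1C[C@@]2(COC(C)=O)O[C@@H]2CC/C(C)=C\[C@H]2OC(=O)C(=C)[C@@H]21
F3 | step 9 | methyl (2Z,4R,6Z,10Z)-6-(acetoxymethyl)-2-(bromomethyl)-4-hydroxy-10-methyl-12-oxododeca-2,6,10-trienoate | O=C/C=C(C)\CC/C=C(\COC(C)=O)C[C@@H](O)/C=C(\CBr)C(=O)OC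
F4 | step 9 | (6R,7R,8R)-14-acetoxy-8-hydroxygermacra-1(10)Z,4Z,11(13)-trien-12,6-olide | O[C@@H]1C/C(COC(C)=O)=C/CC/C(C)=C\[C@H]2OC(=O)C(=C)[C@@H]21
F5 | step 8 | methyl (7R)-7-[(2Z,6Z)-2-(acetoxymethyl)-8-hydroxy-6-methylocta-2,6-dien-1-yl]-2,2-dimethyl-4,7-dihydro-1,3-dioxepine-5-carboxylate | OC/C=C(C)\CC/C=C(\COC(C)=O)C[C@H]1OC(C)(C)OCC(C(=O)OC)=C1
F6 | step 8 | methyl (7R)-7-[(2Z,6Z)-2-(acetoxymethyl)-6-methyl-8-oxoocta-2,6-dien-1-yl]-2,2-dimethyl-4,7-dihydro-1,3-dioxepine-5-carboxylate | O=C/C=C(C)\CC/C=C(\COC(C)=O)C[C@H]1OC(C)(C)OCC(C(=O)OC)=C1
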